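Summer is charged with twice the free monomer of dawn on the same 100 µM of pre-initiator, so I asked how far its chains outgrow dawn's by 50 min.

| flask | free monomer | pre-initiator | remark | time |
|---|---|---|---|---|
| red | 20 mM | 150 µM | run made earlier |  |
| green | 20 mM | 50 µM | run made earlier |  |
| dawn | 20 mM | 100 µM |  | 50 min |
| summer | 40 mM | 100 µM |  | 50 min |

| run | time / min | monomer in chains / % | free monomer / % |
|---|---|---|---|
| red | 1.33 | 3 | 103 |
| red | 3.00 | 4 | 99 |
| red | 6.00 | 5 | 89 |
| red | 10.0 | 22 | 79 |
| red | 12.0 | 30 | 74 |
| red | 20.0 | 53 | 46 |
| green | 1.33 | 0 | 106 |
| green | 2.50 | 2 | 99 |
| green | 4.00 | 0 | 99 |
| green | 6.00 | 1 | 96 |
| green | 10.0 | 6 | 90 |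
| green | 20.0 | 28 | 76 |

(scatter of a reading: 2 percentage points)

* which of the two ends with the longer chains by the average number of monomer units in a chain (chains begun, living or dead) ("neither" if they lie within 10 %) (dawn / summer / neither)
* average number of monomer units in a chain (chains begun, living or dead) at the end, dawn
* average number of monomer units in a chain (chains begun, living or dead) at the end, summer

- the average divides the monomer in chains by the number of chains begun, living and dead together
- what was read earlier has a scatter of 2 percentage points, one standard deviation
- steps thought possible: free monomer + living end -> monomer in chains + living end; free monomer + initiator -> living end + monomer in chains; monomer in chains + living end -> free monomer + living end; pre-initiator <-> initiator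
- the earlier runs do not show the number of chains; that part of a forecast is a guess

I took the numbers in turn. The count of chains begun is unseen. I guessed that it follows the pre-initiator, equal in both flasks, so it cancels in the ratio of lengths, though not in the lengths themselves. For the free monomer the time mattered little: scaling the red run's fall by pre-initiator and time squared gave, with no floor, 3.93 % of dawn's charge at 50 min, so I took adding to chains and falling back to balance by then. For the ratio of lengths, what mattered was where free monomer stops. With equal counts and no floor, that ratio is the ratio of charges; a floor below dawn's charge, shared by both flasks, raises it.

The red run holds 3.00 times the green run's pre-initiator, so, if the pace of the fall follows pre-initiator, at 20.0 min its remaining share of the distance to the floor should be the cube of the green run's. Red's free monomer had fallen 2.25 times as far as green's, and solving gave 2.56 mM, a rough reading from two values with a scatter of 2 percentage points. This floor, the free monomer at which adding and falling back balance, is the equilibrium monomer concentration. Charge less floor made summer's chains 2.15 times dawn's, beyond the margin, so I chose summer.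

The forecast said summer, with 300 for dawn and 500 for summer: “Summer therefore wins.”

The flask gave 349 for dawn and 822 for summer. Free monomer ended at 5.54 mM in dawn and 5.62 mM in summer, from charges of 20 mM and 40 mM. Charge less my floor of 2.56 mM had given 2.15, less than the flask's ratio of 2.36.

    free monomer + living end → monomer in chains + living end, rate k1*[living end]*[free monomer] (k = 78.7 /M/s)
    free monomer + initiator → living end + monomer in chains (k = 0.856 /M/s)
    monomer in chains + living end → free monomer + living end, rate k3*[living end] as long as [monomer in chains] is above zero (k = 0.431 /s)
    pre-initiator ⇌ initiator (K = 0.570, k = 2.00 × 10⁻⁴ /s)

A neighbour of dawn charged with 50 mM of free monomer, all else held, gets 949 from charge less floor, scaled on dawn's length. The computed length there is 1060.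

(The readings were computed on assumed constants, noise included.)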